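**Retrosynthetic overview**
1. Target 11 ⇐ diol 9 by two invertive deoxyhalogenations: side-chain OH → Cl, then ring allylic OH → Br.
2. 9 ⇐ bromomethyl ketone 8 by CBS reduction, which sets the side-chain centre and turns the racemic ring series into separable diastereomers; 8 ⇐ bromo-alcohol 6 by Stille coupling/NBS.
3. 6 ⇐ δ-chloro enone 5 (Luche reduction, cis) ⇐ dienone 4 by 1,6-addition of HCl (C–Cl bond next to the quaternary carbon without any SN2 step).
4. 4 ⇐ 2-bromo-6-methylphenol 2 by ortho-C-methylative dearomatization (creates the CMe2 carbon) ⇐ o-cresol 1.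
5. No ring is formed: the six-membered ring is the benzene ring of o-cresol, carried through after dearomatization.

Assumption: reagents that deliver atoms (NBS, MeI, HCl, the vinylstannane, the halogenating agents) are given by name and SMILES in the steps and are not numbered; racemic compounds 5–8 are named and drawn as the enantiomer that leads to the target, with the prefix rac.

**Step 1**
Reactants: 1 2-methylphenol (o-cresol)
Product: 2 2-bromo-6-methylphenol
Conditions: NBS (1.0 equiv), i-Pr2NH (10 mol%), CH2Cl2, 0 °C to rt
Reagents that add atoms: N-bromosuccinimide, BrN1C(=O)CCC1=O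
Why: Amine-mediated electrophilic aromatic bromination of phenols with NBS is ortho-selective (bromine is delivered within the hydrogen-bonded phenol/N-bromoamine complex), so the only free ortho carbon is brominated; no stereocenter is involved.

**Step 2**
Reactants: 2 2-bromo-6-methylphenol
Product: 5 rac-(5R)-2-bromo-5-chloro-6,6-dimethylcyclohex-2-en-1-one, via lithium 2-bromo-6-methylphenolate 3 (not isolated), via 2-bromo-6,6-dimethylcyclohexa-2,4-dien-1-one 4 (not isolated)
Conditions: n-BuLi (1.0 equiv), toluene, −78 to 25 °C; MeI (5 equiv), sealed tube, 110 °C; filter off LiI; HCl (4 M in 1,4-dioxane, 3 equiv), CH2Cl2, −20 to 0 °C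
Reagents that add atoms: iodomethane, CI; hydrogen chloride, Cl
Why: Proposed new method: the aggregated lithium phenoxide 3 in toluene is alkylated by MeI at the methyl-bearing ortho carbon instead of at oxygen, giving the blocked dienone 4 that cannot re-aromatize (closest known reaction: ortho-C-methylative dearomatization of lithium 2,6-dimethylphenoxide to 2,6,6-trimethylcyclohexa-2,4-dienone, a modest-yielding process), and HCl then protonates 4 to a hydroxypentadienyl cation that chloride captures at the δ-carbon next to the new quaternary centre, γ-protonation of the dienol giving the conjugated α-bromo enone as the thermodynamic product (closest known reactions: conjugate hydrochlorination of enones to β-chloro ketones and 1,6-addition of heteroatom nucleophiles to 2,4-dienones), the C-5 stereocenter being formed racemic and resolved in step 5.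

**Step 3**
Reactants: 5 rac-(5R)-2-bromo-5-chloro-6,6-dimethylcyclohex-2-en-1-one
Product: 6 rac-(1R,5R)-2-bromo-5-chloro-6,6-dimethylcyclohex-2-en-1-ol
Conditions: NaBH4, CeCl3·7H2O, MeOH, −78 °C
Reagents that add atoms: none
Why: Luche reduction gives clean 1,2-reduction of the α-bromo enone, and hydride adds axially to the half-chair with the C-5 chlorine equatorial, on the face away from the pseudoaxial C-6 methyl group, so the new hydroxyl is equatorial and cis to chlorine (substrate control, still racemic).

**Step 4**
Reactants: 6 rac-(1R,5R)-2-bromo-5-chloro-6,6-dimethylcyclohex-2-en-1-ol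
Product: 8 rac-2-bromo-1-[(4R,6S)-4-chloro-6-hydroxy-5,5-dimethylcyclohex-1-en-1-yl]ethan-1-one, via ethoxyvinyl carbinol 7 (not isolated)
Conditions: tributyl(1-ethoxyvinyl)stannane (1.3 equiv), PdCl2(PPh3)2 (5 mol%), toluene, 90 °C; filter through basic Al2O3; NBS (1.05 equiv), THF–H2O (4:1), 0 °C
Reagents that add atoms: tributyl(1-ethoxyvinyl)stannane, CCCC[Sn](CCCC)(CCCC)C(=C)OCC; N-bromosuccinimide, BrN1C(=O)CCC1=O; water, O
Why: Stille coupling at the alkenyl bromide installs a masked acetyl group as its enol ether (the free hydroxyl and the alkyl chloride are inert to zerovalent palladium), and NBS in wet THF brominates the electron-rich enol ether carbon, water hydrolysing the oxocarbenium ion to the bromomethyl ketone with loss of ethanol; no stereocenter is created or touched.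

**Step 5**
Reactants: 8 rac-2-bromo-1-[(4R,6S)-4-chloro-6-hydroxy-5,5-dimethylcyclohex-1-en-1-yl]ethan-1-one
Product: 9 (1S,5R)-2-[(1R)-2-bromo-1-hydroxyethyl]-5-chloro-6,6-dimethylcyclohex-2-en-1-ol
Conditions: (R)-2-methyl-CBS-oxazaborolidine (20 mol%), catecholborane (2.5 equiv), toluene, −78 °C; MeOH, pH 7 buffer; separation of diastereomers on SiO2
Reagents that add atoms: none
Why: Corey–Bakshi–Shibata reduction delivers hydride under catalyst control (ring alkenyl group large, CH2Br small; the free hydroxyl is capped in situ as its catechol borate, so no intramolecular hydride delivery competes) to give the (R)-carbinol in both ring-enantiomeric series, so the (4R,6S) half of racemic 8 gives 9 while the mirror-image half gives the (1R,5S,1′R) diastereomer, which is removed on silica, fixing the absolute configuration of all three stereocenters at the cost of half of the material.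

**Step 6**
Reactants: 9 (1S,5R)-2-[(1R)-2-bromo-1-hydroxyethyl]-5-chloro-6,6-dimethylcyclohex-2-en-1-ol
Product: 10 (1R,5R)-2-[(1S)-2-bromo-1-chloroethyl]-5-chloro-6,6-dimethylcyclohex-2-en-1-ol
Conditions: PPh3 (1.2 equiv), Cl3CC(O)CCl3 (3 equiv), CH2Cl2, −20 to 0 °C
Reagents that add atoms: hexachloroacetone, ClC(Cl)(Cl)C(=O)C(Cl)(Cl)Cl
Why: Appel-type deoxychlorination with PPh3/hexachloroacetone, a reagent pair that converts allylic alcohols to chlorides without allylic transposition, activates the less hindered side-chain hydroxyl (the ring hydroxyl is neopentylic) and chloride displaces the oxyphosphonium group by SN2 with inversion, turning the (R)-carbinol into the (S)-chloride.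

**Step 7**
Reactants: 10 (1R,5R)-2-[(1S)-2-bromo-1-chloroethyl]-5-chloro-6,6-dimethylcyclohex-2-en-1-ol
Product: 11 (4R,6S)-6-bromo-1-[(1S)-2-bromo-1-chloroethyl]-4-chloro-5,5-dimethylcyclohex-1-ene
Conditions: CBr4 (1.5 equiv), PPh3 (1.5 equiv), 2,6-lutidine, CH2Cl2, −20 to 0 °C
Reagents that add atoms: tetrabromomethane, BrC(Br)(Br)Br
Why: Appel reaction in which the ring oxyphosphonium group of the cis (diequatorial) chlorohydrin lies pseudoequatorial and poorly aligned with the alkene π-system, disfavouring ionisation and SN2′ attack, so bromide enters axially by SN2 with inversion and gives the (6S)-bromide trans to the ring chlorine.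

**Compound list**
1 | 2-methylphenol (o-cresol) | Cc1ccccc1O | starting material
2 | 2-bromo-6-methylphenol | Cc1cccc(Br)c1O | intermediate
3 | lithium 2-bromo-6-methylphenolate | [Li+].Cc1cccc(Br)c1[O-] | intermediate (not isolated)
4 | 2-bromo-6,6-dimethylcyclohexa-2,4-dien-1-one | CC1(C)C=CC=C(Br)C1=O | intermediate (not isolated)
5 | rac-(5R)-2-bromo-5-chloro-6,6-dimethylcyclohex-2-en-1-one | CC1(C)[C@H](Cl)CC=C(Br)C1=O | intermediate
6 | rac-(1R,5R)-2-bromo-5-chloro-6,6-dimethylcyclohex-2-en-1-ol (cis) | CC1(C)[C@H](Cl)CC=C(Br)[C@@H]1O | intermediate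
7 | rac-(1S,5R)-5-chloro-2-(1-ethoxyethenyl)-6,6-dimethylcyclohex-2-en-1-ol | CC1(C)[C@H](Cl)CC=C(C(=C)OCC)[C@@H]1O | intermediate (not isolated)
8 | rac-2-bromo-1-[(4R,6S)-4-chloro-6-hydroxy-5,5-dimethylcyclohex-1-en-1-yl]ethan-1-one | CC1(C)[C@H](Cl)CC=C(C(=O)CBr)[C@@H]1O | intermediate
9 | (1S,5R)-2-[(1R)-2-bromo-1-hydroxyethyl]-5-chloro-6,6-dimethylcyclohex-2-en-1-ol | CC1(C)[C@H](Cl)CC=C([C@@H](O)CBr)[C@@H]1O | intermediate
10 | (1R,5R)-2-[(1S)-2-bromo-1-chloroethyl]-5-chloro-6,6-dimethylcyclohex-2-en-1-ol | CC1(C)[C@H](Cl)CC=C([C@H](Cl)CBr)[C@@H]1O | intermediate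
11 | (4R,6S)-6-bromo-1-[(1S)-2-bromo-1-chloroethyl]-4-chloro-5,5-dimethylcyclohex-1-ene | CC1(C)[C@H](Cl)CC=C([C@H](Cl)CBr)[C@H]1Br | target

**Step count**
Total steps: 7. Longest linear sequence: 7 (from o-cresol).

**Three steps most likely to fail**

Step 2 (dearomative C-methylation/1,6-hydrochlorination). O-methylation to the anisole, para-C-methylation and Diels–Alder dimerisation of 4 compete with the desired ortho-alkylation, and acid can trigger a dienone–phenol methyl shift instead of chloride addition. The fallback sets out from 1 and comes back at 4. It breaks the aromaticity by hydrogenation instead of alkylation and builds the dienone by enolate and halogenation chemistry. o-Cresol 1 is hydrogenated selectively to 2-methylcyclohexanone F1 (H2, Pd/C, AlCl3 cat., CH2Cl2). F1 is methylated through the thermodynamic enolate to 2,2-dimethylcyclohexanone F2 (NaH, MeI, THF, reflux; the minor 2,6-isomer is distilled off). F2 is dibrominated at its only enolisable carbon to 6,6-dibromo-2,2-dimethylcyclohexanone F3 (Br2, AcOH), and F3 is dehydrobrominated to 2-bromo-6,6-dimethylcyclohex-2-en-1-one F4 (Li2CO3, LiBr, DMF, 120 °C). F4 is brominated at the γ-carbon to 2,4-dibromo-6,6-dimethylcyclohex-2-en-1-one F5 (NBS, AIBN, PhCF3, 80 °C) and dehydrobrominated again (Li2CO3, LiBr, DMF) to dienone 4, which is hydrochlorinated as in step 2 to give 5.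

Step 6 (side-chain OH → Cl). The neighbouring bromine can participate through a bromonium ion, giving retention or a 1,2-halogen shift; SN2′ attack on the allylic system and reaction at the ring hydroxyl are also possible. The fallback sets out from 9 and comes back at 11. It introduces the chlorine by epoxide opening and both bromines together at the end. Bromohydrin 9 is closed with K2CO3 in MeOH at 0 °C to (1S,5R)-5-chloro-6,6-dimethyl-2-[(2R)-oxiran-2-yl]cyclohex-2-en-1-ol F6, with the carbinol configuration retained. The vinyl epoxide is opened at its allylic carbon with inversion by anhydrous HCl in Et2O at −78 °C to (1R,5R)-5-chloro-2-[(1S)-1-chloro-2-hydroxyethyl]-6,6-dimethylcyclohex-2-en-1-ol F7. The primary and the ring hydroxyl of F7 are then converted into bromides in one Appel reaction (CBr4 and PPh3, 2.5 equiv each, CH2Cl2, 0 °C), the ring centre again with inversion, to give 11 directly.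

Step 7 (ring OH → Br). The carbinol carbon is allylic but neopentylic, so formation of the bulky oxyphosphonium salt may be slow and SN2′ delivery of bromide to the other allylic terminus, or ionisation, may compete with direct inversion. The fallback sets out from 10 and comes back at 11. It separates activation from displacement: 10 is converted with MsCl and Et3N in CH2Cl2 at −30 °C into the isolable (1R,5R)-2-[(1S)-2-bromo-1-chloroethyl]-5-chloro-6,6-dimethylcyclohex-2-en-1-yl methanesulfonate F8. The small sulfonate group is then displaced by anhydrous LiBr in acetone at 0 °C, a non-ionising medium, by SN2 with inversion to give 11.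

**Further compounds**
F1 | step 2 | 2-methylcyclohexanone (racemic) | CC1CCCCC1=O
F2 | step 2 | 2,2-dimethylcyclohexanone | CC1(C)CCCCC1=O
F3 | step 2 | 6,6-dibromo-2,2-dimethylcyclohexanone | CC1(C)CCCC(Br)(Br)C1=O
F4 | step 2 | 2-bromo-6,6-dimethylcyclohex-2-en-1-one | CC1(C)CCC=C(Br)C1=O
F5 | step 2 | 2,4-dibromo-6,6-dimethylcyclohex-2-en-1-one (racemic) | CC1(C)CC(Br)C=C(Br)C1=O
F6 | step 6 | (1S,5R)-5-chloro-6,6-dimethyl-2-[(2R)-oxiran-2-yl]cyclohex-2-en-1-ol | CC1(C)[C@H](Cl)CC=C([C@@H]2CO2)[C@@H]1O
F7 | step 6 | (1R,5R)-5-chloro-2-[(1S)-1-chloro-2-hydroxyethyl]-6,6-dimethylcyclohex-2-en-1-ol | CC1(C)[C@H](Cl)CC=C([C@H](Cl)CO)[C@@H]1O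
F8 | step 7 | (1R,5R)-2-[(1S)-2-bromo-1-chloroethyl]-5-chloro-6,6-dimethylcyclohex-2-en-1-yl methanesulfonate | CC1(C)[C@H](Cl)CC=C([C@H](Cl)CBr)[C@@H]1OS(C)(=O)=O
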